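I want to know what holds most of the substrate at the end of the teal and blue runs, and how much it holds.

- teal: substrate 0.0050 M; partner 3.50 mM; free catalyst 20 µM; time 50 s
- blue: substrate 0.0050 M; partner 3.50 mM; free catalyst 10 µM; time 50 s

    2 catalyst intermediate A → spent catalyst (k1 = 3700 M⁻¹ s⁻¹)
    catalyst intermediate B → released group + catalyst intermediate C (k2 = 2300 s⁻¹)
    catalyst intermediate C → free catalyst + target (k3 = 1300 s⁻¹)
    partner + catalyst intermediate A ⇌ catalyst intermediate B (K4 = 240 M⁻¹, k4 = 33000 M⁻¹ s⁻¹)
    substrate + free catalyst ⇌ catalyst intermediate A (K5 = 140 M⁻¹, k5 = 5100 M⁻¹ s⁻¹)

1. which of these there is most of at the end, counted by the substrate in it, teal (catalyst intermediate C / substrate / catalyst intermediate A / target)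
2. which of these there is most of at the end, counted by the substrate in it, blue (catalyst intermediate C / substrate / catalyst intermediate A / target)
3. the largest of these amounts at the end, in percent of the substrate charged, teal
4. the largest of these amounts at the end, in percent of the substrate charged, blue

- a species is counted by the substrate in it: one spent catalyst counts as two
- a step written with two of one species runs at k times the square of its concentration and takes two of it each time
- run time (teal): 50 s

Partner is the limiting reagent, since 3.50 mM stands against 0.0050 M of substrate. That caps target at 70.0% of the substrate charged, so I ask how much of the partner is used in the time.

At the start, catalyst intermediate A lives about 0.00658 s, far shorter than the run, so I take it to be made as fast as it is used. Its share of the catalyst is then the making rate over the sum of making, return and capture by partner. Substrate and partner fall together, so I freeze this share at its starting value: 14.4%.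

Partner then decays pseudo-first-order. The number of e-foldings of partner in the run, N, is k4 times that share times the catalyst charge times the time: 2.37 in blue. Teal has twice the catalyst, so 4.74.

| Flask | N | Partner left | Target |
|---|---|---|---|
| teal | 4.74 | 0.874% | 69.4% |
| blue | 2.37 | 9.35% | 63.5% |

Is one number enough? In blue, the reckoned end is 1.83 mM of substrate and 0.327 mM of partner, which lifts the share to 16.5%. Against that, pairing takes about 7.64% of the blue catalyst, and 5.64% of catalyst intermediate B returns. These corrections pull against each other, so I keep N.

The forecast says target at 69% in teal and target at 63% in blue, and that “Teal therefore gets close to the cap”.

The flasks give target at 69.3% in teal and target at 63.2% in blue, with 0.960% of the partner charge left in teal and 9.68% in blue.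

In blue at 13.1 s, catalyst intermediate A is made 1.00 times as fast as it is used, and it stands at 15.2% of the catalyst at the end. At the end of blue, the forward step with partner alone takes it 990 times faster than pairing does.

Take blue with 0.0021 M of partner. The share becomes 19.4%, so N is 3.21, which leaves 4.04% of the partner and gives 40.3% target. That flask gives 40.7% target, with 2.98% of its partner left.

The rate constants are those of an exercise, and the outcome is calculated.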